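With the chain numbered from the methylene (C1=C2) through the stereocentres C3 and C4 to the ring carbons C6–C9, the route rests on one disconnection. The tetrasubstituted exocyclic alkene C5=C6 of the 2,5-dihydrofuran ring (O, C6, C7=C8, C9Me2) is traced back to the alkyne C5≡C6 of an open-chain (Z)-enynol. In a single operation, divalent palladium under CO in methanol adds the C9 hydroxyl and a methoxycarbonyl group anti across that alkyne, closing the ring at O–C6, forming C5–CO2Me (the later C5 formyl group) and fixing the alkene geometry. The precursor is the (3R,4S,7Z)-enynol with C3 carrying a pivaloyloxymethyl group, C4 a dimethyl-acetal arm, and the ketone masked as a dioxolane.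

Key step: step 15

Locants used below: C1H2=C2(side chain)–C3–C4(arm)–C5=C6–C7=C8–C9Me2, with the ring oxygen between C9 and C6. "Side chain" is the chain on C2 that ends in the methyl ketone; "arm" is the two-carbon unit on C4.

Assumption: the (R,R)-bromoborane of step 5 is taken to favour the chair that joins the Re face of C3 to the Re face of C4; if its sense of induction is the reverse, the (S,S) reagent is used and nothing else changes.

Remark on protecting groups: the C3 oxygen is carried as a pivalate, not a silyl ether. The alkyne must be freed with fluoride just before the coupling, acid in methanol cannot harm the pivalate, and it falls away in the same hydride step that reduces the C5 ester. The alkyne is carried as its triisopropylsilyl derivative so that the hydroboration cannot touch it.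

Step 1
Reactants: 1 5-chloropentan-2-one
Product: 2 2-(3-chloropropyl)-2-methyl-1,3-dioxolane
Conditions: ethane-1,2-diol, p-TsOH (cat.), toluene, reflux, Dean–Stark trap
Reagents that add atoms: ethane-1,2-diol, OCCO
Why: Acid-catalysed ketalisation with azeotropic removal of water is routine for methyl ketones and masks the carbonyl before the organomagnesium step.

Step 2
Reactants: 2 2-(3-chloropropyl)-2-methyl-1,3-dioxolane; 3 diketene
Product: 5 3-methylidene-6-(2-methyl-1,3-dioxolan-2-yl)hexanoic acid, via Grignard reagent 4 (not isolated)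
Conditions: Mg, THF, reflux; then 3, NiCl2 (5 mol %), THF, 0 °C; cold dilute HCl to pH 3–4
Reagents that add atoms: none
Why: Nickel-catalysed ring opening of diketene by a Grignard reagent cleaves the vinylic C–O bond and should give the 3-methylidene acid directly, the ketal being inert to the organomagnesium.

Step 3
Reactants: 6 (E)-pent-2-en-4-yn-1-ol
Product: 8 (E)-5-(triisopropylsilyl)pent-2-en-4-yn-1-ol, via dilithio dianion 7 (not isolated)
Conditions: n-BuLi (2.1 equiv), THF, −78 °C; then i-Pr3SiCl (1.0 equiv), −78 °C → rt; aq. NH4Cl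
Reagents that add atoms: chlorotriisopropylsilane, CC(C)[Si](Cl)(C(C)C)C(C)C
Why: C-Silylation of the alkoxide–acetylide dianion should occur at the more nucleophilic acetylide carbon, and the bulky silyl group is chosen so that the alkyne stays inert in the later hydroboration.

Step 4
Reactants: 5 3-methylidene-6-(2-methyl-1,3-dioxolan-2-yl)hexanoic acid; 8 (E)-5-(triisopropylsilyl)pent-2-en-4-yn-1-ol
Product: 9 (E)-5-(triisopropylsilyl)pent-2-en-4-yn-1-yl 3-methylidene-6-(2-methyl-1,3-dioxolan-2-yl)hexanoate
Conditions: DCC, DMAP (5 mol %), CH2Cl2, −10 °C → 0 °C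
Reagents that add atoms: none
Why: Steglich esterification at low temperature with little DMAP joins acid and allylic alcohol without moving the 1,1-disubstituted alkene into conjugation.

Step 5
Reactants: 9 enynyl ester (E)-5-(triisopropylsilyl)pent-2-en-4-yn-1-yl 3-methylidene-6-(2-methyl-1,3-dioxolan-2-yl)hexanoate
Product: 11 (3R,4S)-Claisen acid (C3 carboxylic acid; C4 carries a vinyl group and the silylated ethynyl group), via boron ketene acetal 10 (not isolated)
Conditions: (4R,5R)-2-bromo-1,3-bis{[3,5-bis(trifluoromethyl)phenyl]sulfonyl}-4,5-diphenyl-1,3,2-diazaborolidine (1.1 equiv), Et3N, toluene–hexane, −78 °C; then −20 °C → 4 °C; aqueous work-up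
Reagents that add atoms: none
Why: In this enantioselective Ireland–Claisen rearrangement, amine-mediated soft enolisation in the non-polar medium should give the boron ketene acetal with the C2 alkenyl group trans to O–B, whose chair transition state with the (E)-alkene gives the anti relationship of C3 and C4, while the C2-symmetric bis-sulfonamide on boron selects the enolate face (Re at C3, Re at C4) and so sets both centres as 3R,4S.

Step 6
Reactants: 11 (3R,4S)-Claisen acid
Product: 12 (3R,4S)-primary alcohol (C3 hydroxymethyl)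
Conditions: LiAlH4, THF, 0 °C → rt; H2O then aq. NaOH
Reagents that add atoms: none
Why: Lithium aluminium hydride reduction of the carboxylic acid gives the primary alcohol, after which C3 is no longer alpha to a carbonyl and cannot epimerise or conjugate in the following steps.

Step 7
Reactants: 12 (3R,4S)-primary alcohol
Product: 13 (3R,4S)-pivalate (C3 pivaloyloxymethyl)
Conditions: pivaloyl chloride, pyridine, DMAP (cat.), CH2Cl2, 0 °C → rt
Reagents that add atoms: pivaloyl chloride, CC(C)(C)C(=O)Cl
Why: Acylation of the unhindered primary alcohol gives an ester that should survive borane, fluoride, acidic methanol and the palladium step.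

Step 8
Reactants: 13 (3R,4S)-pivalate
Product: 15 (3R,4S)-hydroxyethyl pivalate (C4 arm = CH2CH2OH), via alkylborane 14 (not isolated)
Conditions: bis(3-methylbutan-2-yl)borane (from BH3·SMe2 and 2-methylbut-2-ene; 1.3 equiv), THF, 0 °C; then H2O2, aq. NaOH, 0 °C
Reagents that add atoms: hydrogen peroxide, OO
Why: Hydroboration–oxidation with the hindered dialkylborane is anti-Markovnikov and should select the monosubstituted vinyl group over the 1,1-disubstituted C1=C2 alkene next to the C3 branch and over the alkyne shielded by the triisopropylsilyl group.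

Step 9
Reactants: 15 (3R,4S)-hydroxyethyl pivalate
Product: 16 (3R,4S)-aldehyde (C4 arm = CH2CHO)
Conditions: Dess–Martin periodinane, NaHCO3, CH2Cl2, 0 °C → rt
Reagents that add atoms: none
Why: Dess–Martin oxidation of the primary alcohol stops at the aldehyde under buffered conditions, and this aldehyde has no alpha stereocentre to lose.

Step 10
Reactants: 16 (3R,4S)-aldehyde
Product: 17 (3R,4S)-dimethyl acetal (C4 arm = CH2CH(OMe)2)
Conditions: HC(OMe)3, pyridinium p-toluenesulfonate (cat.), MeOH, rt
Reagents that add atoms: trimethyl orthoformate, COC(OC)OC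
Why: Acid-catalysed acetalisation with the orthoester as water scavenger gives the acyclic acetal, the most easily hydrolysed mask, which keeps the final deprotection mild.

Step 11
Reactants: 17 (3R,4S)-dimethyl acetal
Product: 18 (3R,4S)-terminal alkyne (C5≡C6–H)
Conditions: Bu4NF, THF, 0 °C → rt
Reagents that add atoms: none
Why: Fluoride-induced protodesilylation cleaves the C(sp)–Si bond, while pivalate, acetal and ketal are not attacked by fluoride.

Step 12
Reactants: 19 methyl propiolate
Product: 20 methyl (Z)-3-iodoprop-2-enoate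
Conditions: NaI, AcOH, 70 °C
Reagents that add atoms: sodium iodide, [Na+].[I-]
Why: Hydroiodination of the propiolate with iodide in acetic acid proceeds by anti addition and should give the (Z)-β-iodoacrylate as the kinetic product.

Step 13
Reactants: 20 methyl (Z)-3-iodoprop-2-enoate
Product: 21 (Z)-4-iodo-2-methylbut-3-en-2-ol
Conditions: MeMgBr (2.5 equiv), Et2O, −78 °C → 0 °C; aq. NH4Cl
Reagents that add atoms: methylmagnesium bromide, C[Mg]Br
Why: Double Grignard addition to the ester builds the tertiary alcohol, and at low temperature the (Z)-iodoalkene should be retained.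

Step 14
Reactants: 18 (3R,4S)-terminal alkyne; 21 (Z)-4-iodo-2-methylbut-3-en-2-ol
Product: 22 (3R,4S,7Z)-enynol (C5≡C6–C7H=C8H–C9Me2OH; C3 pivaloyloxymethyl; C4 dimethyl-acetal arm; side chain as dioxolane)
Conditions: PdCl2(PPh3)2 (3 mol %), CuI (6 mol %), Et3N, THF, rt, degassed
Reagents that add atoms: none
Why: Sonogashira coupling of a terminal alkyne with a (Z)-vinyl iodide proceeds with retention of alkene geometry under mild amine conditions and tolerates the free tertiary alcohol.

Step 15
Reactants: 22 (3R,4S,7Z)-enynol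
Product: 23 (3R,4S,5E)-furanylidene methyl ester (C5–CO2Me, C5=C6 exocyclic to the 2,5-dihydrofuran O–C6–C7=C8–C9Me2)
Conditions: PdCl2(MeCN)2 (10 mol %), p-benzoquinone (1.5 equiv), CO (1 atm), MeOH, 0 °C → rt
Reagents that add atoms: carbon monoxide, [C-]#[O+]; methanol, CO
Why: Divalent palladium should coordinate the C5≡C6 alkyne, and the C9 hydroxyl, held over C6 by the (Z)-C7=C8 alkene and the gem-dimethyl group, attacks C6 from the side opposite the metal to give a σ-vinylpalladium at C5 that inserts CO and is cleaved by methanol, after which benzoquinone returns zerovalent palladium to the divalent state. The closest known reaction type is the oxidative cyclisation–alkoxycarbonylation of alkynols and of (Z)-2-en-4-yn-1-ols to (E)-β-alkoxyacrylates; internal alkynes are known in related oxidative heterocyclisation–carbonylations, and the internal alkyne with a branched propargylic carbon (C4) used here extends that class. The dihydrofuran ring closes in the 5-exo-dig mode (O–C6), and the 6-endo alternative should be disfavoured because attack at C5 is hindered by the C4 branch. No stereocentre is created and C3 and C4 are not touched; the anti addition fixes the alkene geometry with the ester trans and C4 cis to the ring oxygen, as in the target. The quaternary C9 blocks aromatisation to a furan, and CO insertion must outrun protonolysis of the crowded vinylpalladium, hence the CO atmosphere and the absence of added acid. Acetal, dioxolane and pivalate are indifferent to neutral methanol, and the C1=C2 alkene is a much poorer partner for the metal than the enynol.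

Step 16
Reactants: 23 (3R,4S,5E)-furanylidene methyl ester
Product: 24 (3R,4S,5E)-diol (C3 hydroxymethyl and C5 hydroxymethyl)
Conditions: i-Bu2AlH (5 equiv), CH2Cl2, −78 °C; aq. KNaC4H4O6 (sodium potassium tartrate) work-up
Reagents that add atoms: none
Why: Diisobutylaluminium hydride reduction takes the β-alkoxyacrylate by 1,2-addition to the allylic alcohol and cleaves the pivalate in the same flask, and the tartrate work-up keeps the acid-labile enol ether away from acid so that the crude diol can be used at once.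

Step 17
Reactants: 24 (3R,4S,5E)-diol
Product: 25 (3R,4S,5E)-hydroxy enal (C5 formyl, C3 hydroxymethyl)
Conditions: MnO2 (activated, excess), CH2Cl2, rt
Reagents that add atoms: none
Why: Manganese dioxide oxidises only the allylic alcohol, giving a vinylogous formate that deactivates the enol ether, and leaves the saturated C3 carbinol.

Step 18
Reactants: 25 (3R,4S,5E)-hydroxy enal
Product: 26 (3R,4S,5E)-dialdehyde (C3 formyl, C5 formyl)
Conditions: Dess–Martin periodinane, NaHCO3, CH2Cl2, 0 °C
Reagents that add atoms: none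
Why: Buffered Dess–Martin oxidation converts the remaining primary alcohol to the aldehyde without epimerising C3 or moving the C1=C2 alkene into conjugation, and the product is carried on directly.

Step 19
Reactants: 26 (3R,4S,5E)-dialdehyde
Product: 27 (3R,4S,5E)-formyl acid (C3 carboxylic acid, C5 formyl)
Conditions: NaClO2, NaH2PO4, 2-methylbut-2-ene, t-BuOH–H2O, 0 °C
Reagents that add atoms: sodium chlorite, [Na+].[O-]Cl=O
Why: Pinnick oxidation should convert the saturated aldehyde, which adds chlorous acid readily, and spare the C5 formyl group, whose carbonyl is deactivated as a hindered vinylogous formate, while the alkene scavenger removes hypochlorite before it can attack the enol ether or the C1=C2 alkene.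

Step 20
Reactants: 27 (3R,4S,5E)-formyl acid
Product: 28 CNP0150297.1, (2R,3S,4E)-4-(5,5-dimethylfuran-2(5H)-ylidene)-5-oxo-2-(6-oxohept-1-en-2-yl)-3-(2-oxoethyl)pentanoic acid
Conditions: 1 M aq. HCl–THF (1:3), 0 °C → rt
Reagents that add atoms: water, O
Why: Acid-catalysed hydrolysis removes the dimethyl acetal and the ketone dioxolane, both fast-hydrolysing masks, while the enol ether should survive because conjugation to the C5 formyl group makes it a vinylogous ester.

Compound list

1 | 5-chloropentan-2-one | CC(=O)CCCCl | starting material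
2 | 2-(3-chloropropyl)-2-methyl-1,3-dioxolane | CC1(CCCCl)OCCO1 | intermediate
3 | diketene (4-methylideneoxetan-2-one) | C=C1CC(=O)O1 | starting material
4 | [3-(2-methyl-1,3-dioxolan-2-yl)propyl]magnesium chloride | CC1(CCC[Mg]Cl)OCCO1 | intermediate
5 | 3-methylidene-6-(2-methyl-1,3-dioxolan-2-yl)hexanoic acid | C=C(CCCC1(C)OCCO1)CC(=O)O | intermediate
6 | (E)-pent-2-en-4-yn-1-ol | OC/C=C/C#C | starting material
7 | dilithium salt of 6 (lithium alkoxide and lithium acetylide) | [Li]OC/C=C/C#C[Li] | intermediate
8 | (E)-5-(triisopropylsilyl)pent-2-en-4-yn-1-ol | OC/C=C/C#C[Si](C(C)C)(C(C)C)C(C)C | intermediate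
9 | (E)-5-(triisopropylsilyl)pent-2-en-4-yn-1-yl 3-methylidene-6-(2-methyl-1,3-dioxolan-2-yl)hexanoate | C=C(CCCC1(C)OCCO1)CC(=O)OC/C=C/C#C[Si](C(C)C)(C(C)C)C(C)C | intermediate
10 | boron ketene acetal of 9, O-bound to the (4R,5R)-1,3-bis{[3,5-bis(trifluoromethyl)phenyl]sulfonyl}-4,5-diphenyl-1,3,2-diazaborolidin-2-yl group, alkenyl group cis to the allyloxy oxygen | C=C(CCCC1(C)OCCO1)/C=C(\OC/C=C/C#C[Si](C(C)C)(C(C)C)C(C)C)OB1N(S(=O)(=O)c2cc(C(F)(F)F)cc(C(F)(F)F)c2)[C@H](c2ccccc2)[C@@H](c2ccccc2)N1S(=O)(=O)c1cc(C(F)(F)F)cc(C(F)(F)F)c1 | intermediate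
11 | (2R,3S)-2-[5-(2-methyl-1,3-dioxolan-2-yl)pent-1-en-2-yl]-3-[(triisopropylsilyl)ethynyl]pent-4-enoic acid | C=C(CCCC1(C)OCCO1)[C@H](C(=O)O)[C@H](C=C)C#C[Si](C(C)C)(C(C)C)C(C)C | intermediate
12 | (2R,3S)-2-[5-(2-methyl-1,3-dioxolan-2-yl)pent-1-en-2-yl]-3-[(triisopropylsilyl)ethynyl]pent-4-en-1-ol | C=C(CCCC1(C)OCCO1)[C@H](CO)[C@H](C=C)C#C[Si](C(C)C)(C(C)C)C(C)C | intermediate
13 | (2R,3S)-2-[5-(2-methyl-1,3-dioxolan-2-yl)pent-1-en-2-yl]-3-[(triisopropylsilyl)ethynyl]pent-4-en-1-yl 2,2-dimethylpropanoate | C=C(CCCC1(C)OCCO1)[C@H](COC(=O)C(C)(C)C)[C@H](C=C)C#C[Si](C(C)C)(C(C)C)C(C)C | intermediate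
14 | B-alkyl bis(3-methylbutan-2-yl)borane from 13, boron on the terminal carbon of the former vinyl group | C=C(CCCC1(C)OCCO1)[C@H](COC(=O)C(C)(C)C)[C@H](CCB(C(C)C(C)C)C(C)C(C)C)C#C[Si](C(C)C)(C(C)C)C(C)C | intermediate
15 | (2R,3S)-3-(2-hydroxyethyl)-2-[5-(2-methyl-1,3-dioxolan-2-yl)pent-1-en-2-yl]-5-(triisopropylsilyl)pent-4-yn-1-yl 2,2-dimethylpropanoate | C=C(CCCC1(C)OCCO1)[C@H](COC(=O)C(C)(C)C)[C@H](CCO)C#C[Si](C(C)C)(C(C)C)C(C)C | intermediate
16 | (2R,3S)-2-[5-(2-methyl-1,3-dioxolan-2-yl)pent-1-en-2-yl]-3-(2-oxoethyl)-5-(triisopropylsilyl)pent-4-yn-1-yl 2,2-dimethylpropanoate | C=C(CCCC1(C)OCCO1)[C@H](COC(=O)C(C)(C)C)[C@H](CC=O)C#C[Si](C(C)C)(C(C)C)C(C)C | intermediate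
17 | (2R,3S)-3-(2,2-dimethoxyethyl)-2-[5-(2-methyl-1,3-dioxolan-2-yl)pent-1-en-2-yl]-5-(triisopropylsilyl)pent-4-yn-1-yl 2,2-dimethylpropanoate | C=C(CCCC1(C)OCCO1)[C@H](COC(=O)C(C)(C)C)[C@H](CC(OC)OC)C#C[Si](C(C)C)(C(C)C)C(C)C | intermediate
18 | (2R,3S)-3-(2,2-dimethoxyethyl)-2-[5-(2-methyl-1,3-dioxolan-2-yl)pent-1-en-2-yl]pent-4-yn-1-yl 2,2-dimethylpropanoate | C=C(CCCC1(C)OCCO1)[C@H](COC(=O)C(C)(C)C)[C@H](CC(OC)OC)C#C | intermediate
19 | methyl propiolate | C#CC(=O)OC | starting material
20 | methyl (Z)-3-iodoprop-2-enoate | COC(=O)/C=C\I | intermediate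
21 | (Z)-4-iodo-2-methylbut-3-en-2-ol | CC(C)(O)/C=C\I | intermediate
22 | (2R,3S,6Z)-3-(2,2-dimethoxyethyl)-8-hydroxy-8-methyl-2-[5-(2-methyl-1,3-dioxolan-2-yl)pent-1-en-2-yl]non-6-en-4-yn-1-yl 2,2-dimethylpropanoate (key-step precursor) | C=C(CCCC1(C)OCCO1)[C@H](COC(=O)C(C)(C)C)[C@H](CC(OC)OC)C#C/C=C\C(C)(C)O | intermediate
23 | methyl (2E,3S,4R)-3-(2,2-dimethoxyethyl)-2-(5,5-dimethylfuran-2(5H)-ylidene)-4-[(2,2-dimethylpropanoyloxy)methyl]-5-methylidene-8-(2-methyl-1,3-dioxolan-2-yl)octanoate (key-step product) | C=C(CCCC1(C)OCCO1)[C@H](COC(=O)C(C)(C)C)[C@H](CC(OC)OC)/C(C(=O)OC)=C1/C=CC(C)(C)O1 | intermediate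
24 | (2R,3S,4E)-3-(2,2-dimethoxyethyl)-4-(5,5-dimethylfuran-2(5H)-ylidene)-2-[5-(2-methyl-1,3-dioxolan-2-yl)pent-1-en-2-yl]pentane-1,5-diol | C=C(CCCC1(C)OCCO1)[C@H](CO)[C@H](CC(OC)OC)/C(CO)=C1/C=CC(C)(C)O1 | intermediate
25 | (2E,3S,4R)-3-(2,2-dimethoxyethyl)-2-(5,5-dimethylfuran-2(5H)-ylidene)-4-(hydroxymethyl)-5-methylidene-8-(2-methyl-1,3-dioxolan-2-yl)octanal | C=C(CCCC1(C)OCCO1)[C@H](CO)[C@H](CC(OC)OC)/C(C=O)=C1/C=CC(C)(C)O1 | intermediate
26 | (2E,3S,4R)-3-(2,2-dimethoxyethyl)-2-(5,5-dimethylfuran-2(5H)-ylidene)-4-formyl-5-methylidene-8-(2-methyl-1,3-dioxolan-2-yl)octanal | C=C(CCCC1(C)OCCO1)[C@H](C=O)[C@H](CC(OC)OC)/C(C=O)=C1/C=CC(C)(C)O1 | intermediate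
27 | (2R,3S,4E)-3-(2,2-dimethoxyethyl)-4-(5,5-dimethylfuran-2(5H)-ylidene)-2-[5-(2-methyl-1,3-dioxolan-2-yl)pent-1-en-2-yl]-5-oxopentanoic acid | C=C(CCCC1(C)OCCO1)[C@H](C(=O)O)[C@H](CC(OC)OC)/C(C=O)=C1/C=CC(C)(C)O1 | intermediate
28 | CNP0150297.1, (2R,3S,4E)-4-(5,5-dimethylfuran-2(5H)-ylidene)-5-oxo-2-(6-oxohept-1-en-2-yl)-3-(2-oxoethyl)pentanoic acid | C=C(CCCC(C)=O)[C@H](C(=O)O)[C@H](CC=O)/C(C=O)=C1/C=CC(C)(C)O1 | target

Total step count: 20. Longest linear sequence: 17 steps (1, 2, 4–11, 14–20).

Steps most likely to fail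

Step 15. The crowded vinylpalladium at C5 may be protonated before it inserts CO, which would give plain cycloisomerisation, or ring closure may drift towards the 6-endo mode at the internal alkyne. Fallback: the cascade is split into two established operations. Setting out from 22, I2 with NaHCO3 in MeCN at 0 °C should bring about anti 5-exo-dig iodoetherification to the (E)-iodoalkylidene dihydrofuran F1. Methoxycarbonylation of this vinyl iodide with Pd(PPh3)4 under CO (1 atm) in MeOH–Et3N–DMF at 50 °C proceeds by oxidative addition to zerovalent palladium, CO insertion and methanolysis, all with retention of alkene geometry, and comes back to the route at 23.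

Step 5. Enolisation of this β,γ-unsaturated ester may give a mixture of enolate geometries or poor facial discrimination, the Lewis-acidic bromoborane may open the dioxolane, and the rearrangement may be slow. Fallback: from 9, the classical Ireland–Claisen rearrangement (LiN(i-Pr)2, THF, −78 °C; Me3SiCl; warm to rt; dilute acid) via the trimethylsilyl ketene acetal F2 should give the anti acid as the racemate, that is 11 together with its mirror image, the (2S,3R) acid F3. Resolution by preparative chromatography on a chiral stationary phase returns to the route at 11.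

Step 19. Chlorite may also attack the C5 formyl group or chlorinate the dienol ether, that is, chemoselectivity between the two aldehydes may be lost. Fallback: the order of the redox adjustments is inverted so that the C3 aldehyde is the only aldehyde present when chlorite is used. From 23, NaOMe in MeOH at rt removes the pivalate to give the hydroxy ester F4, and Dess–Martin oxidation gives the aldehyde ester F5. Pinnick oxidation then gives the acid ester F6, and excess i-Bu2AlH at −78 °C (the aluminium carboxylate is not reduced at this temperature) gives the hydroxy acid F7. MnO2 oxidation of the allylic alcohol comes back to the route at 27.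

Further compounds

F1 | step 15 | (2R,3S,4E)-3-(2,2-dimethoxyethyl)-4-(5,5-dimethylfuran-2(5H)-ylidene)-4-iodo-2-[5-(2-methyl-1,3-dioxolan-2-yl)pent-1-en-2-yl]butyl 2,2-dimethylpropanoate | C=C(CCCC1(C)OCCO1)[C@H](COC(=O)C(C)(C)C)[C@H](CC(OC)OC)/C(I)=C1/C=CC(C)(C)O1
F2 | step 5 | trimethylsilyl ketene acetal of 9, alkenyl group cis to the allyloxy oxygen | C=C(CCCC1(C)OCCO1)/C=C(\OC/C=C/C#C[Si](C(C)C)(C(C)C)C(C)C)O[Si](C)(C)C
F3 | step 5 | (2S,3R)-2-[5-(2-methyl-1,3-dioxolan-2-yl)pent-1-en-2-yl]-3-[(triisopropylsilyl)ethynyl]pent-4-enoic acid (mirror image of 11) | C=C(CCCC1(C)OCCO1)[C@@H](C(=O)O)[C@@H](C=C)C#C[Si](C(C)C)(C(C)C)C(C)C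
F4 | step 19 | methyl (2E,3S,4R)-3-(2,2-dimethoxyethyl)-2-(5,5-dimethylfuran-2(5H)-ylidene)-4-(hydroxymethyl)-5-methylidene-8-(2-methyl-1,3-dioxolan-2-yl)octanoate | C=C(CCCC1(C)OCCO1)[C@H](CO)[C@H](CC(OC)OC)/C(C(=O)OC)=C1/C=CC(C)(C)O1
F5 | step 19 | methyl (2E,3S,4R)-3-(2,2-dimethoxyethyl)-2-(5,5-dimethylfuran-2(5H)-ylidene)-4-formyl-5-methylidene-8-(2-methyl-1,3-dioxolan-2-yl)octanoate | C=C(CCCC1(C)OCCO1)[C@H](C=O)[C@H](CC(OC)OC)/C(C(=O)OC)=C1/C=CC(C)(C)O1
F6 | step 19 | (2R,3S,4E)-3-(2,2-dimethoxyethyl)-4-(5,5-dimethylfuran-2(5H)-ylidene)-5-methoxy-2-[5-(2-methyl-1,3-dioxolan-2-yl)pent-1-en-2-yl]-5-oxopentanoic acid | C=C(CCCC1(C)OCCO1)[C@H](C(=O)O)[C@H](CC(OC)OC)/C(C(=O)OC)=C1/C=CC(C)(C)O1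
F7 | step 19 | (2R,3S,4E)-3-(2,2-dimethoxyethyl)-4-(5,5-dimethylfuran-2(5H)-ylidene)-5-hydroxy-2-[5-(2-methyl-1,3-dioxolan-2-yl)pent-1-en-2-yl]pentanoic acid | C=C(CCCC1(C)OCCO1)[C@H](C(=O)O)[C@H](CC(OC)OC)/C(CO)=C1/C=CC(C)(C)O1
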